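## Retrosynthetic overview

1. The C15 core is split into a C7 enal **4** (from keto ester **1** and phosphonate **2** via enamide **3**) and the commercial C8 dienone **5**.
2. One NHC-catalysed [3+2] annulation makes the only carbocycle, the cyclopentane, as fused β-lactone **6**. It forms C1–C5 and C2–C3 and sets the C1 quaternary / C5 stereodiad.
3. The lactone carbonyl becomes the C2 formyl group (**7**). Dehydration gives enal **8**, iminium transfer hydrogenation gives aldehyde **9** (C3 and C2 reset), and hydride reduction gives alcohol **10**.
4. Mitsunobu etherification with umbelliferone **11** gives **12**; ester cleavage gives ferulsinaic acid **13**. The coumarin ring is purchased, not built.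

Core numbering used throughout: C1 = quaternary carbon (Me, propanoate arm); C2 = CH–CH2OAr; C3 = CH–Me; C4 = CH2; C5 = CH–isobutenyl. Target = (1R,2R,3S,5S): isobutenyl, the C1 arm and the C3 methyl on one face; the C1 methyl and the C2 CH2OAr group on the other.

Assumption: the facial sense of the triazolium catalyst in Step 3 is taken by analogy with known enal annulations; if it is opposite, the enantiomeric catalyst is used.

Assumption: tert-butyl levulinate (**1**) is taken as a catalogue compound; if not, it is one esterification from levulinic acid.

## Route

**Step 1**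
Reactants: **1** tert-butyl 4-oxopentanoate; **2** diethyl {2-[methoxy(methyl)amino]-2-oxoethyl}phosphonate
Product: **3** tert-butyl (4E)-6-[methoxy(methyl)amino]-4-methyl-6-oxohex-4-enoate
Conditions: **2**, NaH, THF, 0 °C; then **1**, rt → 50 °C; chromatographic removal of the minor Z isomer
Reagents that add atoms: **2**, CCOP(=O)(OCC)CC(=O)N(C)OC
Why: Horner–Wadsworth–Emmons olefination of the methyl ketone puts the larger CH2CH2CO2tBu group trans to the amide (E major, expected about 4:1), and the isomers are separated here, where the geometry is configurationally stable.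

**Step 2**
Reactants: **3**
Product: **4** tert-butyl (4E)-4-methyl-6-oxohex-4-enoate
Conditions: DIBAL-H (1.2 equiv), THF, −78 °C; Rochelle salt
Reagents that add atoms: none
Why: Weinreb amide reduction stops at the aldehyde through the chelated tetrahedral aluminium intermediate, the hindered tert-butyl ester survives at −78 °C, and the E geometry is retained.

**Step 3**
Reactants: **4**; **5** (3E)-6-methylhepta-3,5-dien-2-one
Product: **6** tert-butyl 3-[(1S,2R,3S,5R)-2,5-dimethyl-3-(2-methylprop-1-en-1-yl)-7-oxo-6-oxabicyclo[3.2.0]heptan-2-yl]propanoate (cyclopentane-fused cis β-lactone; the configuration at core C2/C3 is inconsequential because both centres are reset in Steps 5–6)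
Conditions: aminoindanol-derived N-mesityl triazolium chloride (10 mol %, enantiomer giving core 1R,5S), DBU (10 mol %), ClCH2CH2Cl, 40 °C, slow addition of **4**
Reagents that add atoms: none (both partners are the listed reactants; the catalyst is not incorporated)
Why: Proposed new method: the carbene adds to enal **4** to give an extended Breslow intermediate (homoenolate equivalent). Cross-benzoin addition to the ketone of **5**, then an intramolecular boat oxy-Cope [3,3] shift (or direct Michael addition at the enone β-carbon rather than the hindered δ-carbon), forges C1–C5 at the fully substituted β-carbon of the enal. The resulting enol azolium closes the ring by intramolecular aldol addition to the methyl ketone (C2–C3), and acylation of the tertiary alkoxide releases the catalyst as the β-lactone. The E geometry of **4** places the propanoate arm cis and the methyl trans to the isobutenyl group, and the aminoindanol backbone shields one face of the Breslow intermediate to fix the absolute configuration at C1 and C5. The closest known reaction type is the NHC-catalysed enal + enone (chalcone or 4-oxoenoate) [3+2] annulation to cyclopentenes and cyclopentane-fused β-lactones; it has not been shown for a β,β-dialkyl enal that must create an all-carbon quaternary stereocentre, nor for an aliphatic dienone acceptor.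

**Step 4**
Reactants: **6**
Product: **7** tert-butyl 3-[(1R,2S,3R,5S)-2-formyl-3-hydroxy-1,3-dimethyl-5-(2-methylprop-1-en-1-yl)cyclopentyl]propanoate
Conditions: DIBAL-H (1.1 equiv), CH2Cl2, −78 °C; Rochelle salt
Reagents that add atoms: none
Why: Partial hydride reduction of the strained β-lactone acyl carbon gives the β-hydroxy aldehyde (the aluminium hemiacetal persists at −78 °C), while the tert-butyl ester and trisubstituted alkene are inert; no stereocentre changes.

**Step 5**
Reactants: **7**
Product: **8** tert-butyl 3-[(1R,5S)-2-formyl-1,3-dimethyl-5-(2-methylprop-1-en-1-yl)cyclopent-2-en-1-yl]propanoate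
Conditions: Bn2NH·TFA (20 mol %), THF, 50 °C (solution carried forward without isolation)
Reagents that add atoms: none
Why: Amine-catalysed aldol dehydration: the enamine of the aldehyde expels the tertiary β-hydroxyl (E1cB, no syn/anti requirement) to give the conjugated tetrasubstituted enal; a retro-aldol/re-aldol condensation path leads to the same five-membered enal, and C1 (quaternary) and C5 (not enolisable) are untouched.

**Step 6**
Reactants: **8**
Product: **9** tert-butyl 3-[(1R,2R,3S,5S)-2-formyl-1,3-dimethyl-5-(2-methylprop-1-en-1-yl)cyclopentyl]propanoate
Conditions: Hantzsch ester (diethyl 2,6-dimethyl-1,4-dihydropyridine-3,5-dicarboxylate, 1.5 equiv) added to the Step 5 solution (Bn2NH·TFA still present), THF, 50 °C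
Reagents that add atoms: none
Why: Metal-free iminium-catalysed transfer hydrogenation (conjugate reduction): the Hantzsch ester delivers hydride to C3 on the face opposite the C5 isobutenyl and C1 propanoate groups, which sets C3 with Me cis to isobutenyl, and enamine/iminium equilibration then places the C2 formyl group trans to the C3 methyl and the C1 arm (thermodynamic).

**Step 7**
Reactants: **9**
Product: **10** tert-butyl 3-[(1R,2R,3S,5S)-2-(hydroxymethyl)-1,3-dimethyl-5-(2-methylprop-1-en-1-yl)cyclopentyl]propanoate
Conditions: crude Step 6 mixture diluted with MeOH, NaBH4, 0 °C; aqueous NH4Cl work-up, chromatography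
Reagents that add atoms: none
Why: Chemoselective borohydride reduction of the aldehyde leaves the tert-butyl ester and the trisubstituted alkene untouched and locks the C2 configuration against further epimerisation.

**Step 8**
Reactants: **10**; **11** umbelliferone (7-hydroxy-2H-chromen-2-one)
Product: **12** tert-butyl 3-[(1R,2R,3S,5S)-1,3-dimethyl-5-(2-methylprop-1-en-1-yl)-2-{[(2-oxo-2H-chromen-7-yl)oxy]methyl}cyclopentyl]propanoate
Conditions: **11** (1.5 equiv), PPh3, DIAD, THF, 0 °C → rt
Reagents that add atoms: **11**, O=c1ccc2ccc(O)cc2o1
Why: Mitsunobu etherification of the primary alcohol with the acidic phenol (pKa about 7.8) forms the aryl ether without touching any stereocentre, the coumarin lactone or the tert-butyl ester.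

**Step 9**
Reactants: **12**
Product: **13** ferulsinaic acid, 3-[(1R,2R,3S,5S)-1,3-dimethyl-5-(2-methylprop-1-en-1-yl)-2-{[(2-oxo-2H-chromen-7-yl)oxy]methyl}cyclopentyl]propanoic acid
Conditions: TMSOTf, 2,6-lutidine, CH2Cl2, 0 °C; aqueous citric acid work-up
Reagents that add atoms: none
Why: Silyl triflate-mediated tert-butyl ester cleavage (loss of isobutene, then hydrolysis of the silyl ester) runs under buffered, non-protic conditions that spare the trisubstituted alkene, the aryl ether and the coumarin lactone.

## Compound list

1 | tert-butyl 4-oxopentanoate (tert-butyl levulinate) | CC(=O)CCC(=O)OC(C)(C)C | starting material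
2 | diethyl {2-[methoxy(methyl)amino]-2-oxoethyl}phosphonate | CCOP(=O)(OCC)CC(=O)N(C)OC | starting material
3 | tert-butyl (4E)-6-[methoxy(methyl)amino]-4-methyl-6-oxohex-4-enoate | CON(C)C(=O)/C=C(C)/CCC(=O)OC(C)(C)C | intermediate
4 | tert-butyl (4E)-4-methyl-6-oxohex-4-enoate | O=C/C=C(C)/CCC(=O)OC(C)(C)C | intermediate
5 | (3E)-6-methylhepta-3,5-dien-2-one | CC(=O)/C=C/C=C(C)C | starting material
6 | tert-butyl 3-[(1S,2R,3S,5R)-2,5-dimethyl-3-(2-methylprop-1-en-1-yl)-7-oxo-6-oxabicyclo[3.2.0]heptan-2-yl]propanoate | CC(C)=C[C@@H]1C[C@@]2(C)OC(=O)[C@H]2[C@]1(C)CCC(=O)OC(C)(C)C | intermediate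
7 | tert-butyl 3-[(1R,2S,3R,5S)-2-formyl-3-hydroxy-1,3-dimethyl-5-(2-methylprop-1-en-1-yl)cyclopentyl]propanoate | CC(C)=C[C@@H]1C[C@@](C)(O)[C@@H](C=O)[C@]1(C)CCC(=O)OC(C)(C)C | intermediate
8 | tert-butyl 3-[(1R,5S)-2-formyl-1,3-dimethyl-5-(2-methylprop-1-en-1-yl)cyclopent-2-en-1-yl]propanoate | CC(C)=C[C@@H]1CC(C)=C(C=O)[C@]1(C)CCC(=O)OC(C)(C)C | intermediate
9 | tert-butyl 3-[(1R,2R,3S,5S)-2-formyl-1,3-dimethyl-5-(2-methylprop-1-en-1-yl)cyclopentyl]propanoate | CC(C)=C[C@@H]1C[C@H](C)[C@@H](C=O)[C@]1(C)CCC(=O)OC(C)(C)C | intermediate
10 | tert-butyl 3-[(1R,2R,3S,5S)-2-(hydroxymethyl)-1,3-dimethyl-5-(2-methylprop-1-en-1-yl)cyclopentyl]propanoate | CC(C)=C[C@@H]1C[C@H](C)[C@@H](CO)[C@]1(C)CCC(=O)OC(C)(C)C | intermediate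
11 | umbelliferone (7-hydroxy-2H-chromen-2-one) | O=c1ccc2ccc(O)cc2o1 | starting material
12 | tert-butyl 3-[(1R,2R,3S,5S)-1,3-dimethyl-5-(2-methylprop-1-en-1-yl)-2-{[(2-oxo-2H-chromen-7-yl)oxy]methyl}cyclopentyl]propanoate | CC(C)=C[C@@H]1C[C@H](C)[C@@H](COc2ccc3ccc(=O)oc3c2)[C@]1(C)CCC(=O)OC(C)(C)C | intermediate
13 | ferulsinaic acid, 3-[(1R,2R,3S,5S)-1,3-dimethyl-5-(2-methylprop-1-en-1-yl)-2-{[(2-oxo-2H-chromen-7-yl)oxy]methyl}cyclopentyl]propanoic acid | CC(C)=C[C@@H]1C[C@H](C)[C@@H](COc2ccc3ccc(=O)oc3c2)[C@]1(C)CCC(=O)O | target

## Summary

Total steps: 9. Steps 5–7 are run in one flask without isolating **8** or **9**, so there are seven isolations. Longest linear sequence: 9 steps from **1**.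

Steps most likely to fail:

1. **Step 3 (proposed new NHC annulation).** Risks are low reactivity of the hindered β,β-dialkyl homoenolate, base-induced E/Z scrambling of **4**, competing 1,6-addition to the dienone, and untested enantio- and diastereocontrol. Fallback (known chemistry): set the C1 quaternary centre by the proline-catalysed Hajos–Parrish aldolisation of 2-methylcyclopentane-1,3-dione with methyl vinyl ketone, choosing the proline enantiomer that gives the required C1 configuration. Conjugate reduction of the enone with silyl enol ether trapping and ozonolysis then gives the C1 propanoic acid arm and a cis C5 formyl group, which a Wittig reaction with isopropylidenetriphenylphosphorane converts to isobutenyl. C3 and C2 are built from the remaining cyclopentanone by α-methylation and one-carbon homologation.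

2. **Step 6 (iminium transfer hydrogenation).** Risks are sluggish iminium formation from the tetrasubstituted, α-quaternary-flanked enal **8** and insufficient facial bias at C3. Fallback: isolate **8**, oxidise it to the methyl ester (Pinnick oxidation, then TMSCHN2), carry out a dissolving-metal (Mg/MeOH) conjugate reduction with base equilibration at C2, and reduce the methyl ester selectively (LiBH4) to **10**. This replaces hydride delivery to an iminium ion with thermodynamically controlled protonation.

3. **Step 4 (partial reduction of the β-lactone).** Risks are over-reduction to the diol and retro-aldol on work-up. Fallback: reduce **6** fully to the 1,3-diol with LiBH4 (the tert-butyl ester is inert), then selectively re-oxidise the primary alcohol with TEMPO/PhI(OAc)2 to reach **7**.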